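## The problem

Target 5, hexacosyl 3-(4-hydroxyphenyl)propanoate, is an achiral wax ester. A para-disubstituted benzene ring (C1' to C6', hydroxyl on C4') is joined through two methylene carbons (C3, then C2) to an ester carbonyl (C1) that carries an unbranched C26 alkoxy chain. No ring has to be closed or fused and there is no stereocenter, so no stereocontrol and no relay of configuration is required. The task is to join three simple pieces through two strategic bonds, the ester C1-O bond and the aryl-alkyl bond C1'-C3, in as few operations as possible. The sensitive groups are the free phenol (acidic, nucleophilic, easily oxidised) and the ester, which excludes strong aqueous base, hydride reagents and late transesterification; any acrylate intermediate can also polymerise by a radical path. The C26 chain is a practical problem of its own: every intermediate is waxy, poorly soluble in cold or polar media and close in polarity to chain-bearing by-products, so each step must be clean enough for crystallisation or a short column. The enabling feature is that C3 lies beta to the carbonyl C1 and is bonded to the sp2 ring carbon C1'. C3 is therefore the electrophilic terminus of an acrylate and C1' can arrive as an aryl-metal nucleophile. A conjugate addition that ends in protonation forms C1'-C3 and delivers the saturated propanoate directly, with the C4' hydroxyl left unprotected.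

## Retrosynthesis

**Cut 1, bond C1'-C3 of 5.** Breaking the bond between the ring carbon C1' and the beta carbon C3 gives 4-hydroxyphenylboronic acid 4 and hexacosyl acrylate 3. This cut is preferred to the benzylic alternatives (C3-C2 or C2-C1) because it is the only one in which both fragments carry their natural polarity without activation: the arene as a boron nucleophile, the chain as a Michael acceptor. The neighbouring cut at the ester C1-O bond would leave the aryl-alkyl bond to be bought ready-made, so it is held in reserve only. The simplification is large: 4 is a shelf reagent and 3 is a plain acrylate ester. The forward reaction, a rhodium-catalysed conjugate arylation, must tolerate a free phenol and an ester. It must add the aryl group only at C3. It must end by protonation of the metal enolate by the aqueous medium, not by beta-hydride elimination.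

**Cut 2, ester C1-O bond of 3.** Disconnecting the acrylate ester gives 1-hexacosanol 1 and acryloyl chloride 2. Acylating the intact C26 alcohol is preferred to assembling the chain, because 1 is purchasable and an acrylate ester is the most direct way to bring in C1 to C3 with C3 already electrophilic. The forward acylation must keep the waxy alcohol in solution and must not trigger polymerisation or conjugate addition to the new acrylate. Compounds 1, 2 and 4 are all purchasable, so the analysis stops here.

## Roads not taken

**Alternative 1:** The benzene ring itself would be disconnected at C1'-C6' and C2'=C3', a Robinson annulation followed by aromatisation. In the forward direction hexacosyl 5-oxopentanoate A2 would be converted by a secondary amine into its enamine, whose alpha carbon (the future C1') adds to methyl vinyl ketone A3. Intramolecular aldol condensation of the keto-aldehyde then closes the carbocycle to give racemic hexacosyl 3-(4-oxocyclohex-2-en-1-yl)propanoate A1, and a dehydrogenation would convert the enone into the phenol of 5.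
- Merits: all ring carbons come from acyclic commodity pieces, the para relation of oxygen and side chain is fixed by the connectivity of the annulation, and the carbon-carbon bonds need no transition metal.
- Weak points: the sequence builds a ring that can be bought with both substituents in place. It creates a stereocenter at C1' only to destroy it. It needs an oxidation-level change at the end, on a substrate whose long chain makes purification hard. A2 is not a stock compound, is prone to self-aldol reaction and would need its own preparation from 1.
- Comparison: at least four steps stand against two. The only point in its favour is that it avoids rhodium and boron. The chosen plan accepts a precious-metal catalyst and in return has no redox adjustment, no wasted stereocenter and half the step count.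

**Alternative 2:** The C26 chain would be cut in its interior, at the bond between the eleventh and twelfth carbons counted from the ester oxygen, and re-formed by mixed Kolbe electrolysis. The acid 12-({3-[4-(2,2-dimethylpropanoyloxy)phenyl]propanoyl}oxy)dodecanoic acid A5 and an excess of palmitic acid A6 would be co-electrolysed at a platinum anode in a partly neutralised alcoholic medium. Both carboxylates lose their carboxyl carbon and the two primary radicals combine to hexacosyl 3-(4-pivaloyloxyphenyl)propanoate A4; removal of the pivalate would then give 5.
- Merits: the expensive C26 alcohol is replaced by two cheap fatty-acid-derived pieces, and a carbon-carbon bond is formed between unactivated sp3 carbons without any metal reagent. On cost of the chain this road is better than the chosen plan, and that has to be admitted.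
- Weak points: radical cross-coupling is statistical, so A4 must be separated from both homodimers and from cation-derived by-products, all long-chain waxes of similar polarity. A5 takes several steps to make. The phenol must be masked against anodic oxidation. The final unmasking must cleave an aryl pivalate selectively beside the alkyl ester that holds the molecule together.
- Comparison: the chosen plan has to buy 1. Against that it sets a convergent two-step sequence, a product defined by a single catalytic event, and no protecting group.

**Alternative 3:** Two bonds at the carbonyl carbon, C2-C1 and C1-O(alkyl), would be cut at once, leading to 4-benzyloxystyrene A8, carbon monoxide A9 and 1-hexacosanol 1. The forward key step is a linear-selective hydroalkoxycarbonylation. A palladium hydride generated from Pd(OAc)2 A10, a bulky chelating di-tert-butylphosphine ligand and a sulfonic acid adds across the styrene, carbon monoxide inserts, and alcoholysis by 1 releases hexacosyl 3-(4-benzyloxyphenyl)propanoate A7. Hydrogenolysis of the benzyl ether would give 5.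
- Merits: the three-component step is fully atom-economical, uses 1 directly with no acrylate and hence no polymerisation risk, and relies on palladium, not rhodium. In atom economy and in bonds formed per step it is at least equal to the chosen plan, and its step count is comparable.
- Weak points: styrenes have an inherent bias towards the branched ester through the benzylic palladium intermediate, so the linear outcome rests entirely on ligand control, and the branched regioisomer would be very hard to remove from a C26 ester. The electron-rich alkoxystyrene can oligomerise under the acid promoter. The alcohol is a stoichiometric waxy solid, not a solvent. Pressurised toxic gas is required. The phenol must be protected and later released.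
- Comparison: the chosen plan fixes regiochemistry through the polarisation of the acrylate, not through a ligand. It runs at ambient pressure under neutral conditions and carries the phenol unprotected to the end.

Key step: step 2

Assumption: 1-hexacosanol 1, acryloyl chloride 2 and 4-hydroxyphenylboronic acid 4 are treated as purchasable materials; the target has no stereocenter, so no stereodescriptor is needed.

## Route

Step 1
Reactants: 1 1-hexacosanol; 2 acryloyl chloride
Product: 3 hexacosyl acrylate (hexacosyl prop-2-enoate)
Conditions: 2 (1.3 equiv), Et3N (1.5 equiv), DMAP (cat.), BHT (trace), toluene, 45 °C, dark
Reagents that add atoms: none
Why: DMAP-catalysed O-acylation of a primary alcohol by an acid chloride (nucleophilic acyl substitution), with triethylamine taking up the hydrogen chloride. Warm toluene keeps the C26 alcohol dissolved, and the radical inhibitor with exclusion of light should suppress polymerisation of the acrylate.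

Step 2
Reactants: 3 hexacosyl acrylate; 4 4-hydroxyphenylboronic acid
Product: 5 hexacosyl 3-(4-hydroxyphenyl)propanoate
Conditions: 4 (2 equiv), [Rh(cod)OH]2 (2.5 mol %), 1,4-dioxane/H2O (10:1), 60 °C, Ar
Reagents that add atoms: none
Why: This is a Hayashi-Miyaura rhodium-catalysed 1,4-addition of an arylboronic acid to an acrylate ester, a known reaction type applied here to a long-chain ester. The hydroxo ligand of [Rh(cod)OH]2 (monovalent rhodium) binds boron of 4, and transmetalation gives a 4-hydroxyphenyl rhodium species without added base. The C2=C3 bond of 3 coordinates and inserts into the aryl-rhodium bond with the aryl group going to the unsubstituted, electrophilic C3; this forms the C1'-C3 bond and an oxa-pi-allyl rhodium enolate. Water protonates the enolate at C2, which releases 5 at the saturated oxidation level and regenerates the hydroxo rhodium catalyst. No ring is closed and no stereocenter is created, so only chemo- and regioselectivity are required. Regiochemistry is fixed by the polarisation of the acrylate and the absence of a substituent at C3. Protonation is favoured over Heck-type beta-hydride elimination by the water-rich medium, the phosphine-free diene ligand and the use of the boronic acid, not the acrylate, in excess. The free phenol and the ester should be inert under these neutral conditions, and the excess of 4 covers losses by protodeboronation.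

## Compound list

1 | 1-hexacosanol | CCCCCCCCCCCCCCCCCCCCCCCCCCO | starting material
2 | acryloyl chloride (prop-2-enoyl chloride) | C=CC(=O)Cl | starting material
3 | hexacosyl acrylate (hexacosyl prop-2-enoate) | CCCCCCCCCCCCCCCCCCCCCCCCCCOC(=O)C=C | intermediate
4 | 4-hydroxyphenylboronic acid | OB(O)c1ccc(O)cc1 | starting material
5 | hexacosyl 3-(4-hydroxyphenyl)propanoate | CCCCCCCCCCCCCCCCCCCCCCCCCCOC(=O)CCc1ccc(O)cc1 | target

## Step count and risk

Total step count: 2.
Longest linear sequence: 2 steps (1 to 3 to 5); compound 4 enters as bought.

The route has only two steps, so beside the key step there is a single other step, and both are assessed.

**Step 2 (key step).** Four processes are the most likely causes of failure: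
- beta-hydride elimination from the rhodium enolate instead of protonation, a Heck-type pathway that also reduces a second molecule of acrylate through the rhodium hydride;
- protonolysis of the aryl rhodium species and protodeboronation of the electron-rich boronic acid before insertion, which starve the cycle of aryl donor;
- addition of the rhodium enolate to a second acrylate, leading to oligomers;
- separation of the waxy acrylate from the aqueous phase, which slows insertion relative to all of these.

The phenolic hydroxyl of 5 gives a polarity handle against non-phenolic wax by-products, but a low conversion would still be costly in 1.

Fallback: the same C1'-C3 bond is made with the ring as the electrophile. Starting from 3, a Mizoroki-Heck coupling with 4-iodophenol (Pd(OAc)2, P(o-tol)3, Et3N, DMF, 90 °C) should give hexacosyl (E)-3-(4-hydroxyphenyl)prop-2-enoate F1. The cycle runs through oxidative addition to zerovalent palladium, insertion at C3 and beta-hydride elimination. Hydrogenation of the C2=C3 bond of F1 (H2, Pd/C, EtOAc/THF, 40 °C) then returns to the route at 5. This costs one extra step for the oxidation-level adjustment, but it does not depend on enolate protonation or on the stability of a boronic acid.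

**Step 1.** Three processes are the likely problems:
- incomplete acylation because the C26 alcohol crystallises from the medium;
- radical polymerisation of the acryloyl unit;
- conjugate addition of chloride or amine to the acrylate during acylation, which gives saturated by-products that co-crystallise with 3.

Fallback: the double bond is introduced only after the ester is in place. Starting from 1, acylation with 3-chloropropanoyl chloride (pyridine, toluene, 45 °C), an acid chloride that cannot polymerise, should give hexacosyl 3-chloropropanoate F2, which can be purified by crystallisation. An E1cB dehydrochlorination of F2 with triethylamine in warm toluene (BHT present) then returns to the route at 3.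

## Further compounds

F1 | step 2 | hexacosyl (E)-3-(4-hydroxyphenyl)prop-2-enoate | CCCCCCCCCCCCCCCCCCCCCCCCCCOC(=O)/C=C/c1ccc(O)cc1
F2 | step 1 | hexacosyl 3-chloropropanoate | CCCCCCCCCCCCCCCCCCCCCCCCCCOC(=O)CCCl
A1 | alternative 1 | hexacosyl 3-(4-oxocyclohex-2-en-1-yl)propanoate (racemic) | CCCCCCCCCCCCCCCCCCCCCCCCCCOC(=O)CCC1CCC(=O)C=C1
A2 | alternative 1 | hexacosyl 5-oxopentanoate | CCCCCCCCCCCCCCCCCCCCCCCCCCOC(=O)CCCC=O
A3 | alternative 1 | methyl vinyl ketone (but-3-en-2-one) | CC(=O)C=C
A4 | alternative 2 | hexacosyl 3-(4-pivaloyloxyphenyl)propanoate | CCCCCCCCCCCCCCCCCCCCCCCCCCOC(=O)CCc1ccc(OC(=O)C(C)(C)C)cc1
A5 | alternative 2 | 12-({3-[4-(2,2-dimethylpropanoyloxy)phenyl]propanoyl}oxy)dodecanoic acid | OC(=O)CCCCCCCCCCCOC(=O)CCc1ccc(OC(=O)C(C)(C)C)cc1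
A6 | alternative 2 | palmitic acid (hexadecanoic acid) | CCCCCCCCCCCCCCCC(=O)O
A7 | alternative 3 | hexacosyl 3-(4-benzyloxyphenyl)propanoate | CCCCCCCCCCCCCCCCCCCCCCCCCCOC(=O)CCc1ccc(OCc2ccccc2)cc1
A8 | alternative 3 | 4-benzyloxystyrene (1-benzyloxy-4-ethenylbenzene) | C=Cc1ccc(OCc2ccccc2)cc1
A9 | alternative 3 | carbon monoxide | [C-]#[O+]
A10 | alternative 3 | palladium diacetate, Pd(OAc)2 | CC(=O)[O-].CC(=O)[O-].[Pd+2]
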